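(All runs come from a simulation for substances that don't exist; noise was put on by code.)

**Slow start.** X dissolved slowly. At 5.00 h, D stood at 31.8%, 31.6% and 32.4% in Monday's, Friday's and Saturday's runs, though X rose from 13 mM to 66 mM. So I asked what end state violet must reach, and whether it gets there.

| flask | E | X | remark | time |
|---|---|---|---|---|
| Monday's | 25 mM | 13 mM | run made earlier |  |
| Friday's | 25 mM | 26 mM | run made earlier |  |
| Saturday's | 25 mM | 66 mM | run made earlier |  |
| Wednesday's | 19 mM | 27.5 mM | run made earlier |  |
| red | 25 mM | 27.5 mM |  | 25 h |
| teal | 40 mM | 10.0 mM |  | 25 h |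
| blue | 50 mM | 60.0 mM |  | 25 h |
| violet | 6.0 mM | 40.0 mM |  | 25 h |

- Monday's (time / h: D / %): 5.00: 31.8; 10.0: 40.2; 15.0: 40.8; 20.0: 40.9; 25.0: 40.9
- Friday's (time / h: D / %): 5.00: 31.6; 10.0: 55.3; 15.0: 63.4; 20.0: 64.3; 25.0: 64.0
- Saturday's (time / h: D / %): 5.00: 32.4; 10.0: 54.6; 15.0: 66.7; 20.0: 72.3; 25.0: 74.9
- Wednesday's (time / h: D / %): 5.00: 35.9; 10.0: 61.7; 15.0: 73.0; 20.0: 76.1; 25.0: 75.7

(readings scatter by 0.3 percentage points)

- amounts and yields of D count L too
- given per volume of solution although it is solid: X
- what may be going on: X <-> Z; Z + D <-> L; E + Z <-> D + Q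
- at the start none of X is in solution

- ranking by amount of D, in percent of the E charged, from high to low, at 25 h (red / teal / blue / violet)
- the same order at 2.5 h (red / teal / blue / violet)
- the amount of D, in percent of the E charged of the flask you put first, at 25 h
- the amount of D, in percent of the E charged of the flask you put last, at 25 h

**The pull.** Let y be the yield of D, L counted. Each D leaves one Q. With solid present, [Z] holds one value, and so does the ratio of [L] to free [D]. E + Z <-> D + Q then gives, at the end, the same value of charged [E] times y squared over one minus y. I called this the pull, an equilibrium measure (thermodynamic control).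

**Lower bound.** Saturday's flask was still climbing, so its last reading gave a pull of at least 55.9 mM. Charged with 6.0 mM of E, violet then ends at 91.1%.

**Upper edge.** Saturday's gains fell to about half per interval, so I estimated that about one more last gain of 2.6 percentage points remained. This was an estimate, not a proof, so for margin I allowed twice that gain. That gave 80.1%, a pull of 80.6 mM, and 93.5% for violet.

**Solid check.** Wednesday's flask, if its solid had gone, held 13.1 mM as Z and L. Adding violet's E gives 19.1 mM, less than its 40.0 mM of X.

**The forecast.** It gave violet > red > blue > teal at the later time and violet > red > teal > blue at the earlier, with 91% and 22.3%: “Violet stays saturated, about 91%”. Its top value stood at the lower edge of my bracket.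

**The flasks.** They gave violet > red > blue > teal and violet > red > teal > blue, with 92.2% and 22.3%. Violet fell inside the bracket .

    X ⇌ Z, rate k1*(cs1 - [Z]) while solid is left; crystals form when [Z] > cs1 (solubility = 11.0 mM, k = 8.60 × 10⁻⁵ s⁻¹)
    Z + D ⇌ L, settled at all times (K = 64.0 M⁻¹)
    E + Z ⇌ D + Q (K = 3.60, k = 0.00910 M⁻¹ s⁻¹)

**Violet's end.** At 25.0 h, E + Z and free D + Q in violet relaxed with a half-life of 1.53 h, both ways counted, which is short against 25 h. Then 53.2% of its X was still solid and [Z] stood at 10.9 mM. Violet's yield reads back as a pull of 65.5 mM, which for the neighbour charged with 24 mM of E gives 77.8%. That neighbour stood at 75.7%, with 11.8% of its X solid and [Z] at 10.0 mM.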